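**Plan**

1. Ring numbering: ring A carries CO2H on C1, heptyl on C2, OMe on C4 and the ether oxygen on C6; ring B carries CO2H on C1', OH on C2', the ether oxygen on C4', OMe on C5' and heptyl on C6'.
2. Retrosynthesis: the C2' phenol is masked as a MOM ether, then both heptyl chains are cut between the benzylic CH2 and the next CH2, leaving a dimethyl diacid and two molecules of 1-bromohexane. The diaryl ether bond O–C6 (ring A) is cut last, giving two benzoates that both derive from methyl orsellinate.
3. Enabling feature: the benzylic carbon on C2 of ring A and that on C6' of ring B each sit ortho to a carboxyl group (on C1 and C1'), so each is acidified by its own carboxylate and both chains can grow from ortho-methyl groups.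
4. Forward: methyl orsellinate gives ring A as an aryl triflate (2 steps) and ring B as a 5-methoxy-2-O-MOM phenol (5 steps). Pd-catalysed C–O coupling joins them, saponification gives the diacid, the twofold lateral alkylation adds both C6 units, and mild acid removes the MOM group.
5. No ring is formed (both benzene rings are bought). The target has no stereogenic element, so no stereocontrol is required.

Key step: step 10

Remark: the target SMILES contains no stereocentre and no stereogenic double bond, so the compound is achiral and is made as the single constitution shown; LDA is taken as a purchased solution.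

**Step 1**
Reactants: 1 methyl orsellinate (methyl 2,4-dihydroxy-6-methylbenzoate)
Product: 2 methyl 2-hydroxy-4-methoxy-6-methylbenzoate
Conditions: MeI (1.05 equiv), K2CO3 (1.1 equiv), acetone, reflux
Reagents that add atoms: iodomethane, CI
Why: Williamson O-methylation; the C4 hydroxyl (para to the ester, free and most acidic) should react selectively because the C2 hydroxyl is tied up in a hydrogen bond to the ester carbonyl.

**Step 2**
Reactants: 2 methyl 2-hydroxy-4-methoxy-6-methylbenzoate
Product: 3 methyl 4-methoxy-6-methyl-2-[(trifluoromethanesulfonyl)oxy]benzoate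
Conditions: Tf2O, pyridine, CH2Cl2, 0 °C → rt
Reagents that add atoms: trifluoromethanesulfonic anhydride, O=S(=O)(OS(=O)(=O)C(F)(F)F)C(F)(F)F
Why: O-sulfonylation of the only free phenol (aryl triflate formation), which turns the C2 oxygen of ring A into a leaving group for cross-coupling.

**Step 3**
Reactants: 1 methyl orsellinate
Product: 4 methyl 4-(benzyloxy)-2-hydroxy-6-methylbenzoate
Conditions: BnBr (1.05 equiv), K2CO3, acetone, reflux
Reagents that add atoms: benzyl bromide, BrCc1ccccc1
Why: Williamson O-benzylation with the same C4-over-C2 selectivity as in step 1, leaving the chelated C2 hydroxyl free to direct the next step.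

**Step 4**
Reactants: 4 methyl 4-(benzyloxy)-2-hydroxy-6-methylbenzoate
Product: 6 methyl 4-(benzyloxy)-2,5-dihydroxy-6-methylbenzoate, via aryl potassium sulfate 5 (not isolated)
Conditions: K2S2O8, 10% aq NaOH/pyridine, 0 °C → rt; then aq HCl, 70 °C
Reagents that add atoms: potassium peroxodisulfate, [K+].[K+].[O-]S(=O)(=O)OOS(=O)(=O)[O-]
Why: Elbs persulfate oxidation; the phenoxide of the C2 hydroxyl should attack peroxodisulfate through its only free para carbon (C5), and acid hydrolysis of the aryl sulfate then frees the C5 hydroxyl while the hindered, chelated methyl ester survives the cold alkali.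

**Step 5**
Reactants: 6 methyl 4-(benzyloxy)-2,5-dihydroxy-6-methylbenzoate
Product: 7 methyl 4-(benzyloxy)-2-hydroxy-5-methoxy-6-methylbenzoate
Conditions: MeI (1.1 equiv), K2CO3, acetone, 40 °C, N2
Reagents that add atoms: iodomethane, CI
Why: Williamson O-methylation; as in the selective 5-O-alkylation of gentisate esters, the non-chelated C5 hydroxyl should react while the hydrogen-bonded C2 hydroxyl stays free, and exclusion of air prevents oxidation of the hydroquinone.

**Step 6**
Reactants: 7 methyl 4-(benzyloxy)-2-hydroxy-5-methoxy-6-methylbenzoate
Product: 8 methyl 4-(benzyloxy)-5-methoxy-2-(methoxymethoxy)-6-methylbenzoate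
Conditions: NaH, DMF, 0 °C; MOMCl, 0 °C → rt
Reagents that add atoms: chloromethyl methyl ether, COCCl
Why: acetal-type O-alkylation (MOM protection); full deprotonation with NaH overcomes the low nucleophilicity of the chelated phenol, and the MOM ether is stable to all later basic steps.

**Step 7**
Reactants: 8 methyl 4-(benzyloxy)-5-methoxy-2-(methoxymethoxy)-6-methylbenzoate
Product: 9 methyl 4-hydroxy-5-methoxy-2-(methoxymethoxy)-6-methylbenzoate
Conditions: H2 (1 atm), 10% Pd/C, EtOAc, rt
Reagents that add atoms: none
Why: catalytic hydrogenolysis of the benzyl ether under neutral conditions should free the C4 hydroxyl without touching the MOM acetal, the methyl ethers or the ester.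

**Step 8**
Reactants: 3 methyl 4-methoxy-6-methyl-2-[(trifluoromethanesulfonyl)oxy]benzoate; 9 methyl 4-hydroxy-5-methoxy-2-(methoxymethoxy)-6-methylbenzoate
Product: 10 methyl 2-[2-methoxy-4-(methoxycarbonyl)-5-(methoxymethoxy)-3-methylphenoxy]-4-methoxy-6-methylbenzoate
Conditions: Pd(OAc)2 (5 mol %), t-BuXPhos (10 mol %), K3PO4, toluene, 100 °C
Reagents that add atoms: none
Why: Buchwald-type Pd-catalysed diaryl ether synthesis; oxidative addition into the triflate (activated by its ortho ester), exchange for the only phenoxide present (C4'–O of 9) and C–O reductive elimination from the bulky biarylphosphine complex should join the rings at O–C6.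

**Step 9**
Reactants: 10 the dimethyl ester from step 8
Product: 11 2-[4-carboxy-2-methoxy-5-(methoxymethoxy)-3-methylphenoxy]-4-methoxy-6-methylbenzoic acid
Conditions: KOH, DMSO/H2O (4:1), 90 °C; then cold 1 M HCl to pH 3–4, 0 °C
Reagents that add atoms: potassium hydroxide, [K+].[OH-]
Why: saponification of the two di-ortho-substituted methyl esters with poorly solvated hydroxide in aqueous DMSO, done while the flanking groups are still methyl; the MOM ether is base-stable and the cold, mildly acidic work-up should spare it.

**Step 10**
Reactants: 11 the dimethyl diacid from step 9; 12 1-bromohexane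
Product: 14 2-[4-carboxy-3-heptyl-2-methoxy-5-(methoxymethoxy)phenoxy]-6-heptyl-4-methoxybenzoic acid, via tetralithium tetraanion 13 (not isolated)
Conditions: LDA (6 equiv), THF, −78 → 0 °C; then 12 (4 equiv), −78 °C → rt; cold 1 M HCl to pH 3–4
Reagents that add atoms: 1-bromohexane, CCCCCCBr
Why: LDA first forms the two lithium carboxylates and then removes one proton from each ortho methyl group (on C2 of ring A and C6' of ring B), giving tetralithium species 13 in which each benzylic carbanion is delocalised into its neighbouring carboxylate as an ortho-quinodimethane-type enediolate; each benzylic carbon then displaces bromide from 12 in an SN2 reaction, so both ArCH2–CH2 bonds form in one operation. The closest known reaction type is the lateral lithiation–alkylation of ortho-toluic acid dianions and 2-alkoxy-6-methylbenzoates with lithium amides and primary halides. No ring is closed and no stereocentre is created. The step needs lateral rather than ring metalation (C3' lies between the OMOM and aryloxy oxygens, C5 between OMe and the aryloxy oxygen): a hindered lithium amide under equilibrating conditions does not ortho-lithiate aryl ethers at a useful rate and should settle on the carboxylate-conjugated benzylic anions, the carboxyl groups on C1 and C1' being what places the charge on the adjacent methyl carbons. It also needs C- over O-alkylation and mono- over dialkylation at each site: the benzylic carbon is far more nucleophilic toward a primary bromide than a lithium carboxylate in THF, and the monoalkylated ArCH2R position is more hindered and less acidic, so a second deprotonation at low temperature should not compete. The ether oxygen insulates the two rings, so the two dianion units should react independently.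

**Step 11**
Reactants: 14 the MOM-protected bis-heptyl diacid from step 10
Product: 15 2-(4-carboxy-3-heptyl-5-hydroxy-2-methoxyphenoxy)-6-heptyl-4-methoxybenzoic acid (target)
Conditions: 3 M aq HCl, THF, 40 °C
Reagents that add atoms: none
Why: acid-catalysed hydrolysis of the MOM acetal, assisted by the neighbouring carboxyl group, should free the C2' phenol under conditions mild enough to avoid decarboxylation of the salicylic acid and cleavage of the methyl ethers.

**Compound list**

1 | methyl orsellinate (methyl 2,4-dihydroxy-6-methylbenzoate) | COC(=O)c1c(C)cc(O)cc1O | starting material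
2 | methyl 2-hydroxy-4-methoxy-6-methylbenzoate | COC(=O)c1c(C)cc(OC)cc1O | intermediate
3 | methyl 4-methoxy-6-methyl-2-[(trifluoromethanesulfonyl)oxy]benzoate | COC(=O)c1c(C)cc(OC)cc1OS(=O)(=O)C(F)(F)F | intermediate
4 | methyl 4-(benzyloxy)-2-hydroxy-6-methylbenzoate | COC(=O)c1c(C)cc(OCc2ccccc2)cc1O | intermediate
5 | potassium 2-(benzyloxy)-4-hydroxy-5-(methoxycarbonyl)-6-methylphenyl sulfate (not isolated) | COC(=O)c1c(C)c(OS(=O)(=O)[O-])c(OCc2ccccc2)cc1O.[K+] | intermediate
6 | methyl 4-(benzyloxy)-2,5-dihydroxy-6-methylbenzoate | COC(=O)c1c(C)c(O)c(OCc2ccccc2)cc1O | intermediate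
7 | methyl 4-(benzyloxy)-2-hydroxy-5-methoxy-6-methylbenzoate | COC(=O)c1c(C)c(OC)c(OCc2ccccc2)cc1O | intermediate
8 | methyl 4-(benzyloxy)-5-methoxy-2-(methoxymethoxy)-6-methylbenzoate | COC(=O)c1c(C)c(OC)c(OCc2ccccc2)cc1OCOC | intermediate
9 | methyl 4-hydroxy-5-methoxy-2-(methoxymethoxy)-6-methylbenzoate | COC(=O)c1c(C)c(OC)c(O)cc1OCOC | intermediate
10 | methyl 2-[2-methoxy-4-(methoxycarbonyl)-5-(methoxymethoxy)-3-methylphenoxy]-4-methoxy-6-methylbenzoate | COC(=O)c1c(C)cc(OC)cc1Oc2cc(OCOC)c(C(=O)OC)c(C)c2OC | intermediate
11 | 2-[4-carboxy-2-methoxy-5-(methoxymethoxy)-3-methylphenoxy]-4-methoxy-6-methylbenzoic acid | Cc1cc(OC)cc(Oc2cc(OCOC)c(C(=O)O)c(C)c2OC)c1C(=O)O | intermediate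
12 | 1-bromohexane | CCCCCCBr | starting material
13 | tetralithium salt of the bis(carboxylate) bis(benzylic) tetraanion of 11 (not isolated) | [Li+].[Li+].[Li+].[Li+].[CH2-]c1cc(OC)cc(Oc2cc(OCOC)c(C(=O)[O-])c([CH2-])c2OC)c1C(=O)[O-] | intermediate
14 | 2-[4-carboxy-3-heptyl-2-methoxy-5-(methoxymethoxy)phenoxy]-6-heptyl-4-methoxybenzoic acid | CCCCCCCc1cc(OC)cc(Oc2cc(OCOC)c(C(=O)O)c(CCCCCCC)c2OC)c1C(=O)O | intermediate
15 | 2-(4-carboxy-3-heptyl-5-hydroxy-2-methoxyphenoxy)-6-heptyl-4-methoxybenzoic acid | CCCCCCCc1cc(OC)cc(Oc2cc(O)c(C(=O)O)c(CCCCCCC)c2OC)c1C(=O)O | target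

**Step count**

Total: 11 steps. Longest linear sequence: 9 steps (steps 3–11, from methyl orsellinate 1 through ring B).

**Steps most likely to fail**

Step 10. The fourfold deprotonation may stay incomplete because the polylithiated dicarboxylate aggregates or precipitates, so that only one chain is extended, or ring metalation next to the MOM ether may intervene. The fallback sets out from diester 10 and generates the two benzylic anions as ester dienolates instead of carboxylate dianions. LDA (2.5 equiv) in THF/DMPU at −78 °C followed by 12 should give methyl 2-[3-heptyl-2-methoxy-4-(methoxycarbonyl)-5-(methoxymethoxy)phenoxy]-6-heptyl-4-methoxybenzoate F1. Hydrolysis of both esters with KOH in DMSO/H2O at 100 °C then returns to the route at 14. The same two benzylic CH2–CH2 bonds are formed; the price is a late hydrolysis of more hindered esters.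

Step 4. The persulfate substitution may stall at a para carbon flanked by a benzyloxy and a methyl group, and prolonged exposure to alkali may start to hydrolyse the ester or over-oxidise the product. The fallback sets out from 4 and reaches the same oxidation pattern through a quinone. Teuber oxidation with Fremy's salt (potassium nitrosodisulfonate, KH2PO4 buffer, acetone/H2O, rt) should give methyl 4-(benzyloxy)-2-methyl-3,6-dioxocyclohexa-1,4-diene-1-carboxylate F2. Reduction with Na2S2O4 in EtOAc/H2O returns to the route at 6.

Step 8. Phenoxide or phosphate may cleave the S–O bond of the triflate and regenerate 2, and C–O reductive elimination may be slow with a phenoxide that is para to an ester. The fallback sets out from 3 and replaces the palladium C–O coupling by a copper-mediated Ullmann etherification of an aryl bromide. Miyaura borylation (B2pin2, Pd(dppf)Cl2, KOAc, dioxane, 80 °C) should give methyl 4-methoxy-6-methyl-2-(4,4,5,5-tetramethyl-1,3,2-dioxaborolan-2-yl)benzoate F3. Bromodeboronation (CuBr2, MeOH/H2O, 80 °C) should give methyl 2-bromo-4-methoxy-6-methylbenzoate F4. Coupling of the bromide with phenol 9 (CuI, picolinic acid, K3PO4, DMSO, 90 °C) returns to the route at 10.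

**Further compounds**

F1 | step 10 | methyl 2-[3-heptyl-2-methoxy-4-(methoxycarbonyl)-5-(methoxymethoxy)phenoxy]-6-heptyl-4-methoxybenzoate | CCCCCCCc1cc(OC)cc(Oc2cc(OCOC)c(C(=O)OC)c(CCCCCCC)c2OC)c1C(=O)OC
F2 | step 4 | methyl 4-(benzyloxy)-2-methyl-3,6-dioxocyclohexa-1,4-diene-1-carboxylate | COC(=O)C1=C(C)C(=O)C(OCc2ccccc2)=CC1=O
F3 | step 8 | methyl 4-methoxy-6-methyl-2-(4,4,5,5-tetramethyl-1,3,2-dioxaborolan-2-yl)benzoate | COC(=O)c1c(C)cc(OC)cc1B1OC(C)(C)C(C)(C)O1
F4 | step 8 | methyl 2-bromo-4-methoxy-6-methylbenzoate | COC(=O)c1c(C)cc(OC)cc1Br
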